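The cyclohexene ring B (C3a'–C4'–C5'–C6'–C7'–C7a') of the propellane half is built one carbon short (ligustilide locants; primes for that half). An (R)-cyclohex-2-enyl ester tethers ring A to a 2,3-dicarboxylated cyclopent-2-enone, and an intramolecular [2+2] photocycloaddition relays the one purchased stereocentre to all four cyclobutane centres, with the cis fusion that five-membered enones ensure. Trimethylsilyldiazomethane then expands the cyclopentanone: its carbonyl carbon (C7') lies between a CH2 and the quaternary, ester-bearing cyclobutane carbon C7a', so only the CH2 should migrate, placing C=O where the C6'=C7' alkene is needed. The tether lactone later supplies the butyl ketone of lactone B and the ring A ketone.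

Key step: step 6

Remarks on the chemistry: unprimed locants are the butenolide half (ring A = C3a, C4, C5, C6, C7, C7a), primed locants the propellane half, and the cyclobutane is C6–C7–C3a'–C7a'. Carbons of intermediates carry the locant they have in the target. (R)-Cyclohex-2-en-1-ol and 1-pentanoylbenzotriazole are assumed to be catalogue compounds.

Step 1
Reactants: 1 tert-butyl acetoacetate; 2 methyl 2-(bromomethyl)acrylate
Product: 3 1-tert-butyl 7-methyl 6-methylidene-3-oxoheptanedioate
Conditions: NaH, THF, 0 °C; n-BuLi, 0 °C; then 2, −78 °C to 0 °C; aq. NH4Cl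
Reagents that add atoms: none
Why: Acetoacetate dianion alkylation, in which the more basic terminal carbanion displaces the allylic bromide (direct or allylic substitution gives the same product) and no stereocentre is formed.

Step 2
Reactants: 3
Product: 5 2-tert-butyl 1-methyl 3-oxocyclopent-1-ene-1,2-dicarboxylate, via alpha-keto ester 4 (not isolated)
Conditions: O3, CH2Cl2/MeOH, −78 °C; Me2S; then piperidine (cat.), AcOH (cat.), CH2Cl2, rt
Reagents that add atoms: none
Why: Ozonolysis of the acrylate C=CH2 gives the alpha-keto ester, and an intramolecular Knoevenagel condensation of the beta-keto ester CH2 onto this activated ketone closes the cyclopentenone (the oxygen brought in by ozone leaves as water).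

Step 3
Reactants: 5
Product: 6 2-(tert-butoxycarbonyl)-3-oxocyclopent-1-ene-1-carboxylic acid
Conditions: Me3SnOH, ClCH2CH2Cl, 70 °C; then 1 M HCl wash
Reagents that add atoms: trimethyltin hydroxide | C[Sn](C)(C)O
Why: Neutral ester hydrolysis with Me3SnOH should cleave the unhindered conjugated methyl ester and spare the tert-butyl ester, while avoiding free hydroxide that could open the ring by retro-Knoevenagel reaction.

Step 4
Reactants: 6; 7 (R)-cyclohex-2-en-1-ol
Product: 8 2-tert-butyl 1-[(1R)-cyclohex-2-en-1-yl] 3-oxocyclopent-1-ene-1,2-dicarboxylate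
Conditions: EDC·HCl, DMAP (cat.), CH2Cl2, 0 °C to rt
Reagents that add atoms: none
Why: Steglich esterification acylates the alcohol oxygen without touching the C–O bond, so the purchased carbinol stereocentre is retained.

Step 5
Reactants: 8
Product: 9 tetracyclic photoadduct (cyclopentanone, cyclobutane, tether lactone, ring A)
Conditions: hν (366 nm), degassed CH2Cl2 (0.005 M), rt
Reagents that add atoms: none
Why: Intramolecular enone–olefin [2+2] photocycloaddition, in which the triplet enone closes first C3a'–C7 (five-membered lactone ring) and then C7a'–C6 to the straight adduct; because the three-atom tether can only span cis positions, the carbinol centre C7a fixes C7, C6, C3a' and C7a', with ring A anti to the cis-fused cyclopentanone.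

Step 6
Reactants: 9
Product: 11 ring-expanded cyclohexanone keto lactone, via alpha-silyl ketone 10 (not isolated)
Conditions: TMSCHN2 (1.5 equiv), Sc(OTf)3 (10 mol %), toluene/CH2Cl2, −20 °C to rt; then 1 M HCl, THF, rt
Reagents that add atoms: trimethylsilyldiazomethane | C[Si](C)(C)C=[N+]=[N-]
Why: Sc(OTf)3 chelates the beta-keto ester of 9, the diazo carbon adds to the C7' carbonyl, and the diazonium alkoxide collapses by 1,2-shift of a ring carbon with loss of N2 to the alpha-silyl ketone 10, which acid protodesilylates. The closest known reaction type is the Lewis-acid-catalysed diazoalkane homologation of cyclic ketones (Tiffeneau–Demjanov-type ring expansion). No ring is closed: the five-membered ring C3a'–C4'–C5'–C7'–C7a' becomes ring B by insertion of one carbon (C6') between C5' and C7', a ring expansion by migration. No stereocentre of 11 is created (the silyl-bearing carbon is transient), and the four cyclobutane centres set in step 5 are not touched. The step needs migration of the CH2 (C5') instead of C7a' and reaction at the ketone instead of the lactone or ester; C7a' is quaternary, carries the electron-withdrawing ester and is held in the cyclobutane, so it should be a poor migrating group, and the bulky silyl ketone should resist a second insertion. The carbonyl therefore ends at C7' with C6' as its only enolisable neighbour, which fixes the later C6'=C7' alkene.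

Step 7
Reactants: 11
Product: 12 enol triflate at C7'
Conditions: KHMDS, THF, −78 °C; then PhNTf2, −78 °C to 0 °C; aq. NH4Cl
Reagents that add atoms: N-phenylbis(trifluoromethanesulfonimide) | O=S(=O)(N(c1ccccc1)S(=O)(=O)C(F)(F)F)C(F)(F)F
Why: Enolate O-sulfonylation; since C7a' is quaternary the ketone can enolise only toward C6', and no other carbonyl in 11 has an alpha-hydrogen.

Step 8
Reactants: 12
Product: 13 cyclohexene lactone tert-butyl ester (ring B complete)
Conditions: Pd(OAc)2 (5 mol %), PPh3 (10 mol %), HCO2H, Bu3N, DMF, 60 °C
Reagents that add atoms: none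
Why: Palladium-catalysed formate reduction of the vinyl triflate (oxidative addition to zerovalent palladium, formate exchange, decarboxylation, reductive elimination) replaces OTf by H and leaves lactone and ester alone.

Step 9
Reactants: 13
Product: 14 lactol (cyclic hemiketal of the C3' butyl ketone with the C7a hydroxyl)
Conditions: n-BuLi (1.1 equiv), THF, −78 °C; aq. NH4Cl at −78 °C
Reagents that add atoms: n-butyllithium | [Li]CCCC
Why: Mono-addition of an organolithium to a gamma-lactone should stop at the lithium hemiketal at −78 °C, the tert-butyl ester on quaternary C7a' being too hindered to compete; the new hemiketal centre forms as a mixture that is erased in step 11.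

Step 10
Reactants: 14
Product: 15 1,4-diketone (C7a ketone, C3' butyl ketone)
Conditions: Dess–Martin periodinane, CH2Cl2, rt
Reagents that add atoms: none
Why: The lactol equilibrates with its open hydroxy ketone, whose secondary alcohol at C7a is oxidised (Dess–Martin oxidation), which removes the relay stereocentre after it has done its work.

Step 11
Reactants: 15
Product: 17 (Z)-butylidene lactone B with ring A ketone, via keto acid 16 (not isolated)
Conditions: TFA, CH2Cl2, rt; concentrate; then TFAA, CH2Cl2, 0 °C to rt
Reagents that add atoms: none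
Why: Acidolysis of the tert-butyl ester followed by dehydrative enol lactonisation of the gamma-keto acid; C3a' is quaternary, so only the exocyclic enol can form, and under acid the (Z)-isomer (propyl syn to the ring oxygen, away from C3a') should be the thermodynamic one.

Step 12
Reactants: 17
Product: 18 2-pentanoyl ketone (1,3-diketone on ring A)
Conditions: 1-pentanoylbenzotriazole, MgBr2·OEt2, i-Pr2NEt, CH2Cl2, rt
Reagents that add atoms: 1-pentanoyl-1H-benzotriazole | CCCCC(=O)n1nnc2ccccc12
Why: Claisen-type C-acylation by soft enolisation; the magnesium enolate can form only toward the CH2 at C3a (C7 is a cyclobutane methine), the amine base should spare the enol lactone, and the new C3a centre is lost by enolisation.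

Step 13
Reactants: 18
Product: 19 cyclohexenyl triflate (C7a–OTf, C3a–pentanoyl)
Conditions: Tf2O, i-Pr2NEt, CH2Cl2, −78 °C
Reagents that add atoms: trifluoromethanesulfonic anhydride | O=S(=O)(OS(=O)(=O)C(F)(F)F)C(F)(F)F
Why: O-sulfonylation of the enolised 1,3-diketone; six-membered 2-acyl ketones enolise with the double bond in the ring, so the ring oxygen at C7a should be triflated to give the C7a=C3a vinyl triflate.

Step 14
Reactants: 19
Product: 20 target CNP0371639.2
Conditions: PdCl2(PPh3)2 (5 mol %), CO (1 atm), Et3N, MeCN, 70 °C
Reagents that add atoms: carbon monoxide | [C-]#[O+]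
Why: Carbonylative lactonisation, in which oxidative addition and CO insertion give an acylpalladium that is trapped by the enol oxygen of the butyl ketone to close the butenolide, the (Z)-butylidene being favoured because the (E)-isomer would press the propyl group against C4.

Compound list
1 | tert-butyl acetoacetate | CC(=O)CC(=O)OC(C)(C)C | starting material
2 | methyl 2-(bromomethyl)acrylate | COC(=O)C(=C)CBr | starting material
3 | 1-tert-butyl 7-methyl 6-methylidene-3-oxoheptanedioate | C=C(CCC(=O)CC(=O)OC(C)(C)C)C(=O)OC | intermediate
4 | 1-tert-butyl 7-methyl 3,6-dioxoheptanedioate (alpha-keto ester, not isolated) | COC(=O)C(=O)CCC(=O)CC(=O)OC(C)(C)C | intermediate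
5 | 2-tert-butyl 1-methyl 3-oxocyclopent-1-ene-1,2-dicarboxylate | COC(=O)C1=C(C(=O)OC(C)(C)C)C(=O)CC1 | intermediate
6 | 2-(tert-butoxycarbonyl)-3-oxocyclopent-1-ene-1-carboxylic acid | OC(=O)C1=C(C(=O)OC(C)(C)C)C(=O)CC1 | intermediate
7 | (R)-cyclohex-2-en-1-ol | O[C@@H]1CCCC=C1 | starting material
8 | 2-tert-butyl 1-[(1R)-cyclohex-2-en-1-yl] 3-oxocyclopent-1-ene-1,2-dicarboxylate | O=C1CCC(C(=O)O[C@@H]2CCCC=C2)=C1C(=O)OC(C)(C)C | intermediate
9 | photoadduct: cyclopentanone (C7'=O) cis-fused at C3a'–C7a' to the cyclobutane, gamma-lactone C3'(=O)–O–C7a, tert-butyl ester on C7a'; lactone, ester and ring A on one cyclobutane face, cyclopentanone on the other; C7a (R), with O, C3a' and C7a' all cis on ring A | O=C1O[C@@H]2CCC[C@H]3[C@@H]2[C@@]14CCC(=O)[C@]34C(=O)OC(C)(C)C | intermediate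
10 | alpha-silyl ketone: as 11 with SiMe3 on C6', mixture at C6' (not isolated) | O=C1O[C@@H]2CCC[C@H]3[C@@H]2[C@@]14CCC([Si](C)(C)C)C(=O)[C@]34C(=O)OC(C)(C)C | intermediate
11 | ring-expanded ketone: as 9 but with a cyclohexanone (C7'=O, new CH2 = C6') | O=C1O[C@@H]2CCC[C@H]3[C@@H]2[C@@]14CCCC(=O)[C@]34C(=O)OC(C)(C)C | intermediate
12 | enol triflate: C7'(OTf)=C6' in ring B, otherwise as 11 | O=C1O[C@@H]2CCC[C@H]3[C@@H]2[C@@]14CCC=C(OS(=O)(=O)C(F)(F)F)[C@]34C(=O)OC(C)(C)C | intermediate
13 | cyclohexene lactone: ring B with C6'=C7', tether lactone and tert-butyl ester intact | O=C1O[C@@H]2CCC[C@H]3[C@@H]2[C@@]14CCC=C[C@]34C(=O)OC(C)(C)C | intermediate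
14 | lactol: C3'(OH)(n-Bu)–O–C7a hemiketal (mixture at C3'), in equilibrium with the C7a-hydroxy butyl ketone | CCCCC1(O)O[C@@H]2CCC[C@H]3[C@@H]2[C@@]14CCC=C[C@]34C(=O)OC(C)(C)C | intermediate
15 | 1,4-diketone: cyclohexanone at C7a, pentanoyl on C3a', tert-butyl ester on C7a' | O=C1CCC[C@H]2[C@@H]1[C@]3(C(=O)CCCC)CCC=C[C@]23C(=O)OC(C)(C)C | intermediate
16 | keto acid: as 15 with CO2H on C7a' (not isolated) | O=C1CCC[C@H]2[C@@H]1[C@]3(C(=O)CCCC)CCC=C[C@]23C(=O)O | intermediate
17 | ketone with complete propellane half: (Z)-butylidene gamma-lactone B, ring B cyclohexene, ring A cyclohexanone (C7a=O) | O=C1CCC[C@H]2[C@@H]1[C@]13CCC=C[C@]21C(=O)O/C3=C\CCC | intermediate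
18 | 1,3-diketone: 17 with pentanoyl on C3a (enolised; C3a not defined) | O=C1C(C(=O)CCCC)CC[C@H]2[C@@H]1[C@]13CCC=C[C@]21C(=O)O/C3=C\CCC | intermediate
19 | vinyl triflate: C7a(OTf)=C3a–C(=O)n-Bu on ring A | FC(F)(F)S(=O)(=O)OC1=C(C(=O)CCCC)CC[C@H]2[C@@H]1[C@]13CCC=C[C@]21C(=O)O/C3=C\CCC | intermediate
20 | CNP0371639.2, the (Z,Z')-ligustilide [2+2] dimer joined C6–C7a' and C7–C3a' | CCC/C=C1\OC(=O)C2=C1CC[C@H]1[C@@H]2[C@]23CCC=C[C@]12C(=O)O/C3=C\CCC | target

Total step count: 14. Longest linear sequence: 14 steps (1 and 2 to 20; alcohol 7 enters in step 4).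

Steps most likely to fail

1. Step 5 (photocycloaddition). The ester tether may stay in its extended s-trans rotamer, so that the alkene does not reach the excited enone within the triplet lifetime and photoreduction or intermolecular dimerisation takes over. The fallback replaces the direct ester by a longer hydroxy-acid spacer. From 7, bromoacetyl bromide and pyridine give (R)-cyclohex-2-en-1-yl bromoacetate F1. The caesium salt of 6 (Cs2CO3, DMF) is alkylated with it to the glycolate-linked diester F2. Irradiation at 366 nm should give the eight-membered dilactone photoadduct F3. Me3SnOH (ClCH2CH2Cl, 70 °C) and then TsOH (toluene, 60 °C) remove the glycolate spacer, and the cis hydroxy acid closes to the gamma-lactone, which returns to the route at 9.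

2. Step 6 (key ring expansion). The hindered, chelated ketone may not add the diazoalkane, or epoxide formation may compete with migration. The fallback is a Saegusa–Ito ring expansion. From 9, TMSOTf and Et3N give the silyl enol ether F4 (enolisation is possible only toward C5'). Et2Zn and CH2I2 give the siloxycyclopropane F5. FeCl3 in DMF and then NaOAc open it to the ring-expanded cyclohexenone F6. Hydrogenation of the enone double bond (H2, Pd/C, EtOAc) returns to the route at 11.

3. Step 13 (enol triflate of the 1,3-diketone). Sulfonylation may occur at the side-chain oxygen and give the exocyclic enol triflate, which cannot lactonise. The fallback fixes the halide position by formylation. From 17, PBr3/DMF (Vilsmeier–Haack bromoformylation, CHCl3, 0 °C to rt) gives the bromo enal F7. n-BuMgBr (THF, −78 °C) adds to the aldehyde to give the allylic alcohol F8. Dess–Martin periodinane gives the bromo enone F9. PdCl2(PPh3)2, CO and Et3N (MeCN, 70 °C) then close the butenolide as in step 14 and return to the route at 20.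

Further compounds
F1 | step 5 | (R)-cyclohex-2-en-1-yl bromoacetate | BrCC(=O)O[C@@H]1CCCC=C1
F2 | step 5 | glycolate-linked diester of 6 and 7 | O=C1CCC(C(=O)OCC(=O)O[C@@H]2CCCC=C2)=C1C(=O)OC(C)(C)C
F3 | step 5 | eight-membered dilactone photoadduct (cyclobutane configured as in 9) | O=C1OCC(=O)O[C@@H]2CCC[C@H]3[C@@H]2[C@@]14CCC(=O)[C@]34C(=O)OC(C)(C)C
F4 | step 6 | trimethylsilyl enol ether of 9 (C7'(OSiMe3)=C5') | O=C1O[C@@H]2CCC[C@H]3[C@@H]2[C@@]14CC=C(O[Si](C)(C)C)[C@]34C(=O)OC(C)(C)C
F5 | step 6 | siloxycyclopropane from F4 | O=C1O[C@@H]2CCC[C@H]3[C@@H]2[C@@]14CC5CC5(O[Si](C)(C)C)[C@]34C(=O)OC(C)(C)C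
F6 | step 6 | ring-expanded cyclohexenone (C7'=O, C5'=C6') | O=C1O[C@@H]2CCC[C@H]3[C@@H]2[C@@]14CC=CC(=O)[C@]34C(=O)OC(C)(C)C
F7 | step 13 | bromo enal (C7a–Br, C3a–CHO) | BrC1=C(C=O)CC[C@H]2[C@@H]1[C@]13CCC=C[C@]21C(=O)O/C3=C\CCC
F8 | step 13 | allylic alcohol (C3a–CH(OH)n-Bu, mixture at the carbinol) | BrC1=C(C(O)CCCC)CC[C@H]2[C@@H]1[C@]13CCC=C[C@]21C(=O)O/C3=C\CCC
F9 | step 13 | bromo enone (C7a–Br, C3a–C(=O)n-Bu) | BrC1=C(C(=O)CCCC)CC[C@H]2[C@@H]1[C@]13CCC=C[C@]21C(=O)O/C3=C\CCC
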